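**Retrosynthetic overview**
1. The last disconnection is the ring-fusion C–C bond shared by the trans-fused γ-lactone and the nine-membered keto-lactam ring. It joins the α-carbon of the ring ketone to the O-bearing lactone carbon. It is therefore the Cα–Cβ bond of a β-acyloxy ketone (aldol retron) whose oxygen lies γ to the lactone carbonyl, so one enolate/aldehyde union followed by 5-exo lactonisation builds both rings.
2. A phenylsulfonyl group on that α-carbon fixes where the enolate forms and is expelled reductively by SmI2. The precursor is an N-alkyl-3-alkylazepan-2-one with a formyl arm and a β-keto sulfone/methyl ester arm.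
3. The β-keto sulfone arm comes from the aspartate β-carboxyl (diazoketone, bromoketone, sulfone). SN2 inversion on methyl (S)-lactate triflate then sets the methyl centre of the fused lactone.
4. The azepanone comes from reductive amination and lactamisation. One partner is an aldehyde acid (CBS reduction, Ireland–Claisen chirality transfer, linear hydroformylation). The other is an amino lactone (L-aspartate thioester plus a chiral zinc homoenolate by Fukuyama coupling, then Felkin–Anh reduction).
5. Ring order: side-chain γ-lactone, then azepanone, then the nine-membered ring and the fused γ-lactone together.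

Key step: step 17

Remark on the chemistry: the sulfone-bearing carbon of the late intermediates is carried as an epimer mixture and written without a descriptor, because step 17 erases it.

Step 1
Reactants: 1 (E)-hex-3-en-2-one
Product: 2 (2R,3E)-hex-3-en-2-ol
Conditions: (S)-Me-CBS (15 mol%), catecholborane, toluene, −78 °C; aqueous work-up
Reagents that add atoms: none
Why: Corey–Bakshi–Shibata reduction, in which the (S)-oxazaborolidine treats the alkenyl group as the large and methyl as the small substituent and should deliver hydride 1,2 to give the (R)-carbinol centre that later steers the Claisen step.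

Step 2
Reactants: 2 (2R,3E)-hex-3-en-2-ol; 3 pent-4-enoyl chloride
Product: 4 (2R,3E)-hex-3-en-2-yl pent-4-enoate
Conditions: Et3N, DMAP (cat.), CH2Cl2, 0 °C to rt
Reagents that add atoms: none
Why: DMAP-catalysed O-acylation of a secondary allylic alcohol, which does not touch the carbinol stereocentre.

Step 3
Reactants: 4 (2R,3E)-hex-3-en-2-yl pent-4-enoate
Product: 7 (2S,3S,4E)-3-ethyl-2-(prop-2-enyl)hex-4-enoic acid, via silyl ketene acetal 5 (not isolated), via trimethylsilyl ester 6 (not isolated)
Conditions: LDA, THF, −78 °C; TMSCl; −78 to 60 °C; 1 M HCl work-up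
Reagents that add atoms: none
Why: Ireland–Claisen rearrangement, in which kinetic LDA/THF enolisation gives the (E)-silyl ketene acetal and a chair transition state with the carbinol methyl equatorial transfers the (R)-C–O chirality to the two new adjacent centres (anti), leaving an (E)-propenyl group as masked aldehyde.

Step 4
Reactants: 7 (2S,3S,4E)-3-ethyl-2-(prop-2-enyl)hex-4-enoic acid
Product: 8 (2S,3S,4E)-3-ethyl-2-(4-oxobutyl)hex-4-enoic acid
Conditions: Rh(acac)(CO)2 (1 mol%), Xantphos (4 mol%), CO/H2 (1:1, 10 bar), toluene, 70 °C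
Reagents that add atoms: carbon monoxide [C-]#[O+]
Why: Linear-selective rhodium/wide-bite-angle diphosphine hydroformylation should convert only the terminal monosubstituted alkene, because the internal, allylically branched (E)-alkene is far less reactive.

Step 5
Reactants: 9 N-benzyloxycarbonyl-L-aspartic acid 4-tert-butyl ester
Product: 10 tert-butyl (3S)-3-(benzyloxycarbonylamino)-4-(ethylsulfanyl)-4-oxobutanoate
Conditions: EtSH, DCC, DMAP (cat.), CH2Cl2, 0 °C
Reagents that add atoms: ethanethiol CCS
Why: Steglich-type thioesterification of the free α-carboxyl group, with the urethane N-protection suppressing racemisation of the amino acid centre.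

Step 6
Reactants: 10 tert-butyl (3S)-3-(benzyloxycarbonylamino)-4-(ethylsulfanyl)-4-oxobutanoate; 11 methyl (R)-3-bromo-2-methylpropanoate
Product: 13 1-tert-butyl 7-methyl (3S,6S)-3-(benzyloxycarbonylamino)-6-methyl-4-oxoheptanedioate, via organozinc bromide 12 (not isolated)
Conditions: 11, Zn dust, I2 (cat.), DMA, 70 °C; then 10, PdCl2(PPh3)2 (5 mol%), toluene, rt
Reagents that add atoms: none
Why: Fukuyama coupling of a thioester and a zinc homoenolate is neutral, stops at the ketone and should leave both the α-amino centre and the methyl centre (β to zinc, brought in by 11) unchanged.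

Step 7
Reactants: 13 1-tert-butyl 7-methyl (3S,6S)-3-(benzyloxycarbonylamino)-6-methyl-4-oxoheptanedioate
Product: 15 tert-butyl (3S)-3-(benzyloxycarbonylamino)-3-[(2S,4S)-4-methyl-5-oxooxolan-2-yl]propanoate, via hydroxy ester 14 (not isolated)
Conditions: L-Selectride, THF, −78 °C; then AcOH, −78 °C to rt
Reagents that add atoms: none
Why: Felkin–Anh-controlled reduction of an α-carbamoylamino ketone by a bulky, non-chelating borohydride should give the syn amino alcohol (new S carbinol centre), which lactonises only onto the methyl ester because the tert-butyl ester resists alkoxide attack.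

Step 8
Reactants: 15 tert-butyl (3S)-3-(benzyloxycarbonylamino)-3-[(2S,4S)-4-methyl-5-oxooxolan-2-yl]propanoate
Product: 16 tert-butyl (3S)-3-amino-3-[(2S,4S)-4-methyl-5-oxooxolan-2-yl]propanoate
Conditions: H2 (1 atm), 10% Pd/C, EtOAc, rt; filtered and used at once
Reagents that add atoms: none
Why: Hydrogenolysis of the benzyl carbamate leaves ester, lactone and all stereocentres intact, and immediate use limits lactone-to-lactam acyl migration.

Step 9
Reactants: 8 (2S,3S,4E)-3-ethyl-2-(4-oxobutyl)hex-4-enoic acid; 16 tert-butyl (3S)-3-amino-3-[(2S,4S)-4-methyl-5-oxooxolan-2-yl]propanoate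
Product: 18 (2S,3S,4E)-2-[4-({(1S)-3-tert-butoxy-1-[(2S,4S)-4-methyl-5-oxooxolan-2-yl]-3-oxopropyl}amino)butyl]-3-ethylhex-4-enoic acid, via imine 17 (not isolated)
Conditions: NaBH(OAc)3, ClCH2CH2Cl, 0 °C to rt
Reagents that add atoms: none
Why: Borohydride reductive amination, in which the unhindered aldehyde condenses quickly with the α-branched primary amine, whose bulk should stop the reaction at monoalkylation.

Step 10
Reactants: 18 (2S,3S,4E)-2-[4-({(1S)-3-tert-butoxy-1-[(2S,4S)-4-methyl-5-oxooxolan-2-yl]-3-oxopropyl}amino)butyl]-3-ethylhex-4-enoic acid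
Product: 19 tert-butyl (3S)-3-{(3S)-3-[(3S,4E)-hex-4-en-3-yl]-2-oxoazepan-1-yl}-3-[(2S,4S)-4-methyl-5-oxooxolan-2-yl]propanoate
Conditions: DIC, HOAt, 2,4,6-collidine, CH2Cl2/DMF (5 mM), rt
Reagents that add atoms: none
Why: Carbodiimide/HOAt lactamisation (7-exo-trig) of an ε-amino acid, in which the activated carboxyl outcompetes the lactone carbonyl for the secondary amine and the weak base limits α-epimerisation.

Step 11
Reactants: 19 tert-butyl (3S)-3-{(3S)-3-[(3S,4E)-hex-4-en-3-yl]-2-oxoazepan-1-yl}-3-[(2S,4S)-4-methyl-5-oxooxolan-2-yl]propanoate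
Product: 20 (3S)-3-{(3S)-3-[(3S,4E)-hex-4-en-3-yl]-2-oxoazepan-1-yl}-3-[(2S,4S)-4-methyl-5-oxooxolan-2-yl]propanoic acid
Conditions: TFA/CH2Cl2 (1:2), 0 °C to rt
Reagents that add atoms: none
Why: Acidolysis of the tert-butyl ester (E1 loss of the tert-butyl cation) is tolerated by lactam, lactone and the disubstituted alkene.

Step 12
Reactants: 20 (3S)-3-{(3S)-3-[(3S,4E)-hex-4-en-3-yl]-2-oxoazepan-1-yl}-3-[(2S,4S)-4-methyl-5-oxooxolan-2-yl]propanoic acid
Product: 22 (3S)-1-{(1S)-4-diazo-1-[(2S,4S)-4-methyl-5-oxooxolan-2-yl]-3-oxobutyl}-3-[(3S,4E)-hex-4-en-3-yl]azepan-2-one, via mixed anhydride 21 (not isolated)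
Conditions: i-BuOCOCl, N-methylmorpholine, THF, −20 °C; then CH2N2, Et2O, 0 °C
Reagents that add atoms: diazomethane C=[N+]=[N-]
Why: Arndt–Eistert-type acylation of diazomethane by a mixed carbonic anhydride adds the future ring-fusion carbon under neutral conditions that spare the lactone.

Step 13
Reactants: 22 (3S)-1-{(1S)-4-diazo-1-[(2S,4S)-4-methyl-5-oxooxolan-2-yl]-3-oxobutyl}-3-[(3S,4E)-hex-4-en-3-yl]azepan-2-one
Product: 24 (3S)-3-[(3S,4E)-hex-4-en-3-yl]-1-{(1S)-1-[(2S,4S)-4-methyl-5-oxooxolan-2-yl]-3-oxo-4-(phenylsulfonyl)butyl}azepan-2-one, via bromomethyl ketone 23 (not isolated)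
Conditions: 48% aq HBr (1.0 equiv), THF, 0 °C; then PhSO2Na, DMF, rt
Reagents that add atoms: sodium benzenesulfinate [Na+].[O-]S(=O)c1ccccc1
Why: Protonation of the diazoketone and bromide capture, followed by SN2 S-alkylation of the sulfinate, is the classical base-free route to a β-keto sulfone.

Step 14
Reactants: 25 methyl (S)-lactate
Product: 26 methyl (S)-2-(trifluoromethylsulfonyloxy)propanoate
Conditions: Tf2O, 2,6-lutidine, CH2Cl2, −78 to 0 °C
Reagents that add atoms: triflic anhydride O=S(=O)(OS(=O)(=O)C(F)(F)F)C(F)(F)F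
Why: O-sulfonylation breaks no bond at the stereocentre, so the chiral-pool configuration is retained in an excellent SN2 electrophile.

Step 15
Reactants: 24 (3S)-3-[(3S,4E)-hex-4-en-3-yl]-1-{(1S)-1-[(2S,4S)-4-methyl-5-oxooxolan-2-yl]-3-oxo-4-(phenylsulfonyl)butyl}azepan-2-one; 26 methyl (S)-2-(trifluoromethylsulfonyloxy)propanoate
Product: 27 methyl (2R,6S)-6-{(3S)-3-[(3S,4E)-hex-4-en-3-yl]-2-oxoazepan-1-yl}-2-methyl-6-[(2S,4S)-4-methyl-5-oxooxolan-2-yl]-4-oxo-3-(phenylsulfonyl)hexanoate (epimers at C-3)
Conditions: NaH (1.0 equiv), THF, 0 °C; then 26, −40 °C to rt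
Reagents that add atoms: none
Why: SN2 C-alkylation of the soft β-keto sulfone carbanion (the only site deprotonated) by an α-triflyloxy ester proceeds with inversion and sets the methyl centre of the future fused lactone.

Step 16
Reactants: 27 methyl (2R,6S)-6-{(3S)-3-[(3S,4E)-hex-4-en-3-yl]-2-oxoazepan-1-yl}-2-methyl-6-[(2S,4S)-4-methyl-5-oxooxolan-2-yl]-4-oxo-3-(phenylsulfonyl)hexanoate
Product: 29 methyl (2R,6S)-2-methyl-6-[(2S,4S)-4-methyl-5-oxooxolan-2-yl]-4-oxo-6-{(3S)-2-oxo-3-[(2R)-1-oxobutan-2-yl]azepan-1-yl}-3-(phenylsulfonyl)hexanoate (epimers at C-3), via ozonide 28 (not isolated)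
Conditions: O3, CH2Cl2, −78 °C; then PPh3, −78 °C to rt; used at once
Reagents that add atoms: ozone [O-][O+]=O
Why: Ozonolysis with reductive work-up cleaves the only C=C bond under neutral conditions, so the α-branched aldehyde centre should not epimerise.

Step 17
Reactants: 29 methyl (2R,6S)-2-methyl-6-[(2S,4S)-4-methyl-5-oxooxolan-2-yl]-4-oxo-6-{(3S)-2-oxo-3-[(2R)-1-oxobutan-2-yl]azepan-1-yl}-3-(phenylsulfonyl)hexanoate
Product: 32 target, via samarium(III) enolate 30 (not isolated), via samarium(III) aldolate 31 (not isolated)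
Conditions: SmI2 (2.5 equiv), THF, −78 °C, slow addition of 29 (final 2 mM); −78 to −20 °C; pH 7 buffer
Reagents that add atoms: none
Why: Proposed new method: two electron transfers from SmI2 to the β-keto sulfone (much easier to reduce than the aldehyde, lactam, ester or lactone) expel benzenesulfinate and leave the samarium(III) enolate 30 only on the carbon that carried sulfur; the oxophilic Sm(III) also binds the formyl oxygen, the enolate carbon attacks the formyl carbon through a closed Zimmerman–Traxler array to make the ring-fusion bond, and the aldolate oxygen of 31 then displaces methoxide from the γ-placed methyl ester. The closest known reaction types are the SmI2 Reformatsky-type aldol cyclisation of α-bromo ketone aldehydes, which closes eight-membered carbocycles, and the SmI2 desulfonylation of β-keto sulfones; new here are the sulfone as aldol trigger, the bridged nine-membered ring and the lactonising end. Ring closures: the nine-membered ring forms by a 9-(enolendo)-exo-trig aldol addition that turns the azepanone into the 1-azabicyclo[6.4.1]tridecane core, and the γ-lactone by a 5-exo-trig acyl substitution. Stereocentres: the carbinol carbon should be set by the neighbouring ethyl-bearing centre (Felkin–Anh attack anti to the azepanone carbon), and the ketone α-carbon by the ester-chelated (Z)-enolate in the chair array (syn aldol, equal to the trans-fused lactone); as the only readily enolisable centre it can also settle into this more stable trans arrangement, while the lactate-derived methyl centre is not touched. Selectivity: the sulfone position fixes the enolate away from the CH2 next to the nitrogen-bearing carbon (whose enolate would eject the lactam by E1cB), reduction potentials secure chemoselectivity, and slow addition to excess SmI2 at high dilution favours ring closure over proton transfer from unreduced 29 or dimerisation.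

**Compound list**
1 | (E)-hex-3-en-2-one | CC/C=C/C(C)=O | starting material
2 | (2R,3E)-hex-3-en-2-ol | C[C@@H](O)/C=C/CC | intermediate
3 | pent-4-enoyl chloride | C=CCCC(Cl)=O | starting material
4 | (2R,3E)-hex-3-en-2-yl pent-4-enoate | C=CCCC(=O)O[C@H](C)/C=C/CC | intermediate
5 | (E)-trimethylsilyl ketene acetal of 4 | C=CC/C=C(/O[Si](C)(C)C)O[C@H](C)/C=C/CC | intermediate
6 | trimethylsilyl (2S,3S,4E)-3-ethyl-2-(prop-2-enyl)hex-4-enoate | CC[C@H]([C@H](CC=C)C(=O)O[Si](C)(C)C)/C=C/C | intermediate
7 | (2S,3S,4E)-3-ethyl-2-(prop-2-enyl)hex-4-enoic acid | CC[C@H]([C@H](CC=C)C(O)=O)/C=C/C | intermediate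
8 | (2S,3S,4E)-3-ethyl-2-(4-oxobutyl)hex-4-enoic acid | CC[C@H]([C@H](CCCC=O)C(O)=O)/C=C/C | intermediate
9 | N-benzyloxycarbonyl-L-aspartic acid 4-tert-butyl ester | O=C(OCc1ccccc1)N[C@@H](CC(=O)OC(C)(C)C)C(O)=O | starting material
10 | tert-butyl (3S)-3-(benzyloxycarbonylamino)-4-(ethylsulfanyl)-4-oxobutanoate | O=C(OCc1ccccc1)N[C@@H](CC(=O)OC(C)(C)C)C(=O)SCC | intermediate
11 | methyl (R)-3-bromo-2-methylpropanoate | BrC[C@H](C)C(=O)OC | starting material
12 | [(2R)-3-methoxy-2-methyl-3-oxopropyl]zinc bromide | Br[Zn]C[C@H](C)C(=O)OC | intermediate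
13 | 1-tert-butyl 7-methyl (3S,6S)-3-(benzyloxycarbonylamino)-6-methyl-4-oxoheptanedioate | O=C(OCc1ccccc1)N[C@@H](CC(=O)OC(C)(C)C)C(=O)C[C@H](C)C(=O)OC | intermediate
14 | 1-tert-butyl 7-methyl (3S,4S,6S)-3-(benzyloxycarbonylamino)-4-hydroxy-6-methylheptanedioate | O=C(OCc1ccccc1)N[C@@H](CC(=O)OC(C)(C)C)[C@@H](O)C[C@H](C)C(=O)OC | intermediate
15 | tert-butyl (3S)-3-(benzyloxycarbonylamino)-3-[(2S,4S)-4-methyl-5-oxooxolan-2-yl]propanoate | O=C(OCc1ccccc1)N[C@@H](CC(=O)OC(C)(C)C)[C@@H]1C[C@H](C)C(=O)O1 | intermediate
16 | tert-butyl (3S)-3-amino-3-[(2S,4S)-4-methyl-5-oxooxolan-2-yl]propanoate | N[C@@H](CC(=O)OC(C)(C)C)[C@@H]1C[C@H](C)C(=O)O1 | intermediate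
17 | (E)-imine of 8 and 16 | CC[C@H]([C@H](CCC/C=N/[C@@H](CC(=O)OC(C)(C)C)[C@@H]1C[C@H](C)C(=O)O1)C(O)=O)/C=C/C | intermediate
18 | secondary amino acid from 8 and 16 (full name in step 9) | CC[C@H]([C@H](CCCCN[C@@H](CC(=O)OC(C)(C)C)[C@@H]1C[C@H](C)C(=O)O1)C(O)=O)/C=C/C | intermediate
19 | tert-butyl (3S)-3-{(3S)-3-[(3S,4E)-hex-4-en-3-yl]-2-oxoazepan-1-yl}-3-[(2S,4S)-4-methyl-5-oxooxolan-2-yl]propanoate | CC[C@H]([C@@H]1CCCCN([C@@H](CC(=O)OC(C)(C)C)[C@@H]2C[C@H](C)C(=O)O2)C1=O)/C=C/C | intermediate
20 | (3S)-3-{(3S)-3-[(3S,4E)-hex-4-en-3-yl]-2-oxoazepan-1-yl}-3-[(2S,4S)-4-methyl-5-oxooxolan-2-yl]propanoic acid | CC[C@H]([C@@H]1CCCCN([C@@H](CC(O)=O)[C@@H]2C[C@H](C)C(=O)O2)C1=O)/C=C/C | intermediate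
21 | isobutyl carbonic mixed anhydride of 20 | CC[C@H]([C@@H]1CCCCN([C@@H](CC(=O)OC(=O)OCC(C)C)[C@@H]2C[C@H](C)C(=O)O2)C1=O)/C=C/C | intermediate
22 | diazomethyl ketone (full name in step 12) | CC[C@H]([C@@H]1CCCCN([C@@H](CC(=O)C=[N+]=[N-])[C@@H]2C[C@H](C)C(=O)O2)C1=O)/C=C/C | intermediate
23 | bromomethyl ketone corresponding to 22 | CC[C@H]([C@@H]1CCCCN([C@@H](CC(=O)CBr)[C@@H]2C[C@H](C)C(=O)O2)C1=O)/C=C/C | intermediate
24 | β-keto phenyl sulfone (full name in step 13) | CC[C@H]([C@@H]1CCCCN([C@@H](CC(=O)CS(=O)(=O)c3ccccc3)[C@@H]2C[C@H](C)C(=O)O2)C1=O)/C=C/C | intermediate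
25 | methyl (S)-lactate | C[C@H](O)C(=O)OC | starting material
26 | methyl (S)-2-(trifluoromethylsulfonyloxy)propanoate | C[C@H](OS(=O)(=O)C(F)(F)F)C(=O)OC | intermediate
27 | alkylated β-keto sulfone, (2R)-methyl ester arm, sulfone carbon as epimers (full name in step 15) | CC[C@H]([C@@H]1CCCCN([C@@H](CC(=O)C([C@H](C)C(=O)OC)S(=O)(=O)c3ccccc3)[C@@H]2C[C@H](C)C(=O)O2)C1=O)/C=C/C | intermediate
28 | secondary ozonide (5-methyl-1,2,4-trioxolan-3-yl) of 27 | CC[C@H]([C@@H]1CCCCN([C@@H](CC(=O)C([C@H](C)C(=O)OC)S(=O)(=O)c3ccccc3)[C@@H]2C[C@H](C)C(=O)O2)C1=O)C4OOC(C)O4 | intermediate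
29 | aldehyde β-keto sulfone (full name in step 16) | CC[C@H]([C@@H]1CCCCN([C@@H](CC(=O)C([C@H](C)C(=O)OC)S(=O)(=O)c3ccccc3)[C@@H]2C[C@H](C)C(=O)O2)C1=O)C=O | intermediate
30 | (Z)-samarium(III) enolate of the desulfonylated keto ester aldehyde | CC[C@H]([C@@H]1CCCCN([C@@H](C/C(O[Sm](I)I)=C/[C@H](C)C(=O)OC)[C@@H]2C[C@H](C)C(=O)O2)C1=O)C=O | intermediate
31 | samarium(III) aldolate with the nine-membered ring closed and the methyl ester still open | CC[C@H]1[C@H](O[Sm](I)I)[C@@H]([C@H](C)C(=O)OC)C(=O)C[C@@H]([C@@H]2C[C@H](C)C(=O)O2)N2CCCC[C@@H]1C2=O | intermediate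
32 | target | CC[C@H]1[C@@H]2OC(=O)[C@@H](C)[C@H]2C(=O)C[C@@H]([C@@H]2C[C@H](C)C(=O)O2)N2CCCC[C@@H]1C2=O | target

**Total step count:** 17. **Longest linear sequence:** 12 steps (5, 6, 7, 8, 9, 10, 11, 12, 13, 15, 16, 17; the branch 1, 2, 3, 4 followed by 9 to 17 is equally long).

**Steps most likely to fail**

Risk 1, step 17.
- What may go wrong: ring closure may be slow because of the strain of the bridged nine-membered ring. The samarium enolate could then be protonated or could migrate towards the nitrogen side. Facial selectivity at the aldehyde may also be poor.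
- Fallback (known chemistry): it sets out from 29 and returns at 32. The sulfone is kept as an acidifying group, and the ring is closed by a polar route under thermodynamic drive.
- Soft enolisation with LiCl/DBU in MeCN at high dilution lets the doubly stabilised carbanion add to the aldehyde. Lactonisation of the aldolate pulls the equilibrium towards the ring-fusion α-phenylsulfonyl derivative of the target F1.
- A separate, standard reductive desulfonylation of this β-keto sulfone (SmI2 in THF/MeOH at −78 °C, or aluminium amalgam) with a proton source present then gives 32, the ring-fusion carbon being protonated to the trans-fused lactone.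

Risk 2, step 15.
- What may go wrong: the ambident enolate may be O-alkylated. Substitution between two secondary centres may be slow. The triflate may eliminate to the acrylate.
- Fallback: it sets out from 11 and 20 and returns at 27. It makes the ketone-to-sulfone carbon bond last and takes the methyl centre from the same chiral bromide that supplies the side-chain lactone.
- Bromide 11 and PhSO2Na in DMF give methyl (R)-2-methyl-3-(phenylsulfonyl)propanoate F2. Acid hydrolysis (aq HCl, dioxane) gives (R)-2-methyl-3-(phenylsulfonyl)propanoic acid F3.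
- Acid 20 and carbonyldiimidazole give the acyl imidazolide of 20 F4.
- The dilithio dianion of F3 (n-BuLi, THF, −78 °C) is protected against β-elimination by its carboxylate. F4 acylates it at the sulfonyl carbon to give the β-keto sulfone carboxylic acid F5. Methylation with TMSCHN2 then gives 27.

Risk 3, step 7.
- What may go wrong: a chelated and a Felkin–Anh transition state may compete and erode facial selectivity at the ketone. The alkoxide may attack the carbamate.
- Fallback: it sets out from 10 and returns at 15. The carbinol centre is made by C–C bond formation instead of by reduction.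
- Fukuyama reduction of 10 (Et3SiH, Pd/C, acetone) gives tert-butyl (3S)-3-(benzyloxycarbonylamino)-4-oxobutanoate F6.
- Organozinc 12 is transmetalated to the chlorotitanium homoenolate and adds to F6 under chelation control, which for an aldehyde gives the syn amino alcohol 14. This lactonises to 15 on acidic work-up.

**Further compounds**
F1 | step 17 | ring-fusion α-phenylsulfonyl derivative of the target | CC[C@H]1[C@@H]2OC(=O)[C@@H](C)C2(S(=O)(=O)c3ccccc3)C(=O)C[C@@H]([C@@H]2C[C@H](C)C(=O)O2)N2CCCC[C@@H]1C2=O
F2 | step 15 | methyl (R)-2-methyl-3-(phenylsulfonyl)propanoate | O=S(=O)(c1ccccc1)C[C@H](C)C(=O)OC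
F3 | step 15 | (R)-2-methyl-3-(phenylsulfonyl)propanoic acid | O=S(=O)(c1ccccc1)C[C@H](C)C(O)=O
F4 | step 15 | acyl imidazolide of 20 | CC[C@H]([C@@H]1CCCCN([C@@H](CC(=O)n3ccnc3)[C@@H]2C[C@H](C)C(=O)O2)C1=O)/C=C/C
F5 | step 15 | β-keto sulfone carboxylic acid (free acid of 27) | CC[C@H]([C@@H]1CCCCN([C@@H](CC(=O)C([C@H](C)C(O)=O)S(=O)(=O)c3ccccc3)[C@@H]2C[C@H](C)C(=O)O2)C1=O)/C=C/C
F6 | step 7 | tert-butyl (3S)-3-(benzyloxycarbonylamino)-4-oxobutanoate | O=C(OCc1ccccc1)N[C@@H](CC(=O)OC(C)(C)C)C=O
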